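# Synthesis plan for 3,5,7,3',4'-pentahydroxy-6,8-dimethoxyflavone (16)

## The problem

The target 16 is a flavonol: a benzopyran-4-one in which ring A and ring C share the C4a–C8a bond, with a catechol ring B on C2. It has no stereocentre, so the task is one of substitution pattern and oxidation level. The only stereocentres that arise on the way, C2 and C3 of an epoxide, are destroyed in the operation that makes them.

Ring A is fully substituted. Five oxygens stand in a row (O1 on C8a, 8-OMe, 7-OH, 6-OMe, 5-OH) and C4 sits on C4a. Two of these oxygens must end methylated between free neighbours, so the methyl groups have to arrive with a starting material and every other oxygen should carry one kind of group that leaves under neutral conditions.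

The free compound combines a 3-hydroxy-4-pyranone, a catechol and a very electron-rich ring A, all of which oxidise readily in air and base. The 6-methoxy group next to the chelating 5-OH would not survive Lewis-acid ether cleavage. The phenols should therefore be released only in the last step.

Two features open the structure. C4 is a lone carbonyl carbon held between C4a and C3, so it can come from carbon monoxide. Ring A is symmetric about the axis through C4a and C7: O1 and the 5-OH, and the 6- and 8-methoxy groups, are pairwise equivalent in a 2-iodoresorcinol. C3, C2 and ring B then form an arylalkyne. The price is that the alkyne delivers C3 as CH, so the 3-OH must be added after ring C is closed.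

## Retrosynthesis

**16 from 15.** The four O–benzyl bonds at O5, O7, O3' and O4' are cut last. Benzyl is preferred to methyl (indistinguishable from the 6- and 8-OMe groups) and to acetal groups (acid on a sensitive polyphenol), because one neutral hydrogenolysis frees all four phenols together. The forward step must leave the two methyl ethers and the C2–C3 double bond alone.

**15 from 13, through epoxide 14.** The C3–O bond is cut. Since the alkyne of the key step supplies C3 as CH, this oxygen cannot be carried through ring closure and must be added afterwards. Epoxidation of the C2–C3 double bond followed by acid isomerisation is chosen over base-mediated C3 functionalisation because it is neutral to mildly acidic. It requires O5 to be capped, which leads back to flavone 12 through benzylation of the chelated 5-OH. That benzyl is the same group as the other three and costs no extra deprotection step.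

**12 from 6, 8 and 9 (key disconnection).** Three bonds are cut at once: C4a–C4, C4–C3 and O1–C2. This takes a 38-carbon flavone back to iodoresorcinol 6, arylalkyne 8 and carbon monoxide 9, passing forward through ynone 10 and enaminone 11. A cut at O1–C2 and C2–C3 alone (a diketone cyclisation) would need an acetophenone whose two ortho oxygens are differentiated. The three-bond cut lets ring A stay symmetric, so either hydroxyl of 6 may close the ring. The forward reaction must insert CO before alkynylation and close the six-membered ring rather than a five-membered one.

**6 from 5, 5 from 3 through 4, 3 from 2, 2 from 1.** The C–I bond of 6 goes back to resorcinol 5, whose only free ring position lies between the two hydroxyls. The two C–O bonds of 5 go back, through bis(boronate) 4, to the two C–Br bonds of dibromide 3. These two sites are symmetry-equivalent, so both oxygens are installed in one operation. The C–Br bonds go back to benzyl ether 2, where electrophilic substitution of a 1,2,3-trioxygenated benzene falls at exactly the two positions needed. The O–benzyl bond of 2 leads to 2,6-dimethoxyphenol 1, which already holds both methyl ethers of the target around the future O7.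

**8 from 7.** The alkyne carbon–carbon triple bond is traced to the aldehyde carbon of 3,4-bis(benzyloxy)benzaldehyde 7 by a one-carbon homologation. This is one step, against two for coupling a protected acetylene to a halocatechol ether, and it uses a commercial aldehyde that already carries the ring B benzyl groups.

## Roads not taken

**Alternative 1: ring C closed at C2–C3 by intramolecular ester olefination.** The cut is the C2=C3 double bond. In the forward step the keto-stabilised ylide A2, held next to an aroyl ester on ring A, attacks the ester carbonyl and loses the phosphine oxide to give the fully benzylated flavone A1, which is the same structure as 13.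
- Merits: no transition metal and no pressurised CO. O5 arrives already benzylated. The sensitive free iodoresorcinol 6 is avoided.
- Weak points: A2 needs a hexasubstituted acetophenone in which the two oxygens flanking the acyl group are different (one benzyl ether, one aroyl ester), so the symmetry of ring A is thrown away. After diol 5 it would take C-acylation, selective mono-benzylation, esterification of a hindered chelated phenol, α-halogenation, phosphonium salt formation and the olefination. The ylide is stabilised and the ester is flanked on both sides, so the ring closure needs forcing conditions.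
- Comparison: the endgame is identical to the chosen plan, since A1 equals 13 and still lacks the 3-OH. The alternative is safer in handling. The chosen plan sets against it three steps from 5 to 13 instead of about six, and a convergent union of the two halves.

**Alternative 2: reductive pinacol closure to a flavan-3,4-diol.** The cut is C3–C4. In the forward step dialdehyde A4 is treated with SmI2; the ketyl of the aryl aldehyde adds to the aliphatic aldehyde and closes ring C as diol A3.
- Merits: the C3 oxygen is built in during ring closure, which is a real advantage over the chosen plan. The diastereoselectivity of the pinacol is irrelevant, because a double oxidation would give a 3,4-dione whose enol is the flavonol.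
- Weak points: A4 is an α-aryloxy-α-aryl acetaldehyde, prone to enolisation and hydration. SmI2 is known to cleave α-oxygenated carbonyl compounds reductively, which here would break O1–C2 instead of forming C3–C4. The ether O1–C2 must be made by alkylating a phenol flanked on both sides with a secondary benzylic electrophile. Ring A again has to be desymmetrised (formyl, aryl ether and benzyl ether in a row). Two oxidation levels must be climbed back after the closure.
- Comparison: better in where the 3-oxygen comes from. Weaker in step count and in the reliability of its key step. The chosen plan accepts a late C3 oxidation in exchange for a ring closure of a known type.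

**Alternative 3: ring C closed at the aryl ether bond.** The cut is O1–C8a. In the forward step the 2-bromoaryl 1,3-diketone A6 cyclises under CuI, 1,10-phenanthroline and Cs2CO3 by intramolecular O-arylation of its enolate to give the pentabenzyl flavonol A5.
- Merits: the 3-oxygen is carried in as a benzyl ether on the central carbon of the diketone, so after ring closure only one hydrogenolysis remains. That is one step against three in the chosen endgame, with no dioxirane.
- Weak points: the ring A half of A6 bears bromine, acyl, two benzyloxy and two methoxy groups with no symmetry. Starting from 1, the two positions next to the methoxy groups must be functionalised differently (one bromine, one oxygen) and a carbonyl added, which is far longer than the four steps to 6. The diketone must be assembled by a Claisen-type acylation involving a benzoyl unit flanked on both sides. The C–Br bond to be attacked lies between a methoxy group and the acyl group on a very electron-rich ring, and a 2-alkoxy-1,3-diketone can undergo retro-Claisen cleavage under hot carbonate.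
- Comparison: the endgame is better than that of the chosen plan. The chosen plan sets against it a symmetric, short ring A synthesis and a one-step union of three components, for a lower overall count.

Key step: step 6

## Route

Remarks on the chemistry:
- Compounds 1, 7 and 9 and all reagents are taken as commercial.
- Enaminone 11 is drawn as the E isomer. Its push–pull double bond is geometrically mobile and the geometry has no bearing on the product.
- Epoxide 14 is racemic and necessarily cis-fused; one enantiomer is drawn.

Step 1
Reactants: 1 2,6-dimethoxyphenol
Product: 2 2-(benzyloxy)-1,3-dimethoxybenzene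
Conditions: BnBr, K2CO3, DMF, 60 °C
Reagents that add atoms: benzyl bromide, BrCc1ccccc1
Why: Williamson ether synthesis on the phenoxide of 1; the benzyl group on the future O7 leaves with the others in the last step.

Step 2
Reactants: 2 2-(benzyloxy)-1,3-dimethoxybenzene
Product: 3 3-(benzyloxy)-1,5-dibromo-2,4-dimethoxybenzene
Conditions: NBS (2.1 equiv), MeCN, 0 °C to rt, dark
Reagents that add atoms: N-bromosuccinimide, O=C1CCC(=O)N1Br
Why: Electrophilic aromatic bromination; in a 1,2,3-trialkoxybenzene the central alkoxy group is twisted out of conjugation, so each bromine enters ortho to one outer methoxy group and para to the other, and the position para to the benzyloxy group stays free.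

Step 3
Reactants: 3 3-(benzyloxy)-1,5-dibromo-2,4-dimethoxybenzene
Product: 5 5-(benzyloxy)-4,6-dimethoxybenzene-1,3-diol, via bis(pinacolboronate) 4 (not isolated)
Conditions: B2pin2, PdCl2(dppf) (5 mol %), KOAc, 1,4-dioxane, 95 °C; filter; then 30% aq H2O2, aq NaOH, THF, 0 °C
Reagents that add atoms: bis(pinacolato)diboron, CC1(C)OB(OC1(C)C)B1OC(C)(C)C(C)(C)O1 (supplies the boryl groups of 4, none of which remains in 5); hydrogen peroxide, OO (supplies both new hydroxyl oxygens of 5)
Why: Miyaura borylation of both C–Br bonds followed by peroxide oxidation of the aryl boronates (aryl migration from boron to oxygen); both operations are standard for alkoxy-substituted aryl bromides, and the two sites are equivalent so no selectivity is asked.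

Step 4
Reactants: 5 5-(benzyloxy)-4,6-dimethoxybenzene-1,3-diol
Product: 6 5-(benzyloxy)-2-iodo-4,6-dimethoxybenzene-1,3-diol
Conditions: I2, NaHCO3, THF/H2O, 0 °C, dark
Reagents that add atoms: iodine, II
Why: Electrophilic iodination of a resorcinol under bicarbonate, the usual entry to 2-iodoresorcinols; the carbon between the two hydroxyls is the only free ring position and is activated by both.

Step 5
Reactants: 7 3,4-bis(benzyloxy)benzaldehyde
Product: 8 1,2-bis(benzyloxy)-4-ethynylbenzene
Conditions: dimethyl (1-diazo-2-oxopropyl)phosphonate, K2CO3, MeOH/THF, rt
Reagents that add atoms: dimethyl (1-diazo-2-oxopropyl)phosphonate, COP(=O)(OC)C(=[N+]=[N-])C(C)=O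
Why: Seyferth–Gilbert homologation with the Ohira–Bestmann reagent; methanolysis releases the diazomethylphosphonate anion, which olefinates the aldehyde, and loss of N2 with a 1,2-hydrogen shift gives the terminal alkyne under conditions that leave benzyl ethers untouched.

Step 6
Reactants: 6 5-(benzyloxy)-2-iodo-4,6-dimethoxybenzene-1,3-diol; 8 1,2-bis(benzyloxy)-4-ethynylbenzene; 9 carbon monoxide
Product: 12 7-(benzyloxy)-2-[3,4-bis(benzyloxy)phenyl]-5-hydroxy-6,8-dimethoxy-4H-chromen-4-one, via ynone 10 (not isolated), via enaminone 11 (not isolated)
Conditions: CO (20 bar), PdCl2(PPh3)2 (5 mol %), Et2NH, 120 °C, autoclave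
Reagents that add atoms: diethylamine, CCNCC (adds its nitrogen and ethyl groups to 11 only; they are expelled on ring closure, and every heavy atom of 12 comes from 6, 8 and 9)
Why: This is a carbonylative Sonogashira coupling followed by amine-mediated cyclisation, the known palladium route from 2-iodophenols, terminal alkynes and CO to flavones. PdCl2(PPh3)2 is reduced in the flask to zerovalent palladium, which inserts into the C–I bond of 6; CO insertion gives an aroyl palladium species, and copper-free alkynylation by 8 with reductive elimination forms C4a–C4 and C4–C3 in ynone 10. Diethylamine adds to the aryl-bearing alkyne carbon to give enaminone 11, and a flanking phenol attacks that same carbon in a 6-endo-trig addition–elimination that forms O1–C2, expels the amine and closes ring C. No stereocentre is created. The step needs carbonylation to beat direct alkynylation (which would end in a benzofuran) and six-ring closure to beat 5-exo closure to an aurone. CO pressure, the absence of copper and the ready migration of the electron-rich, doubly ortho-substituted aryl group to CO should secure the first; passage through the enaminone, whose electrophilic carbon is C2, should secure the second. No regiochemical question arises, because the mirror plane of 6 through C–I and C–OBn makes the two hydroxyls equivalent; the one not used becomes the chelated 5-OH, which is inert under the conditions.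

Step 7
Reactants: 12 7-(benzyloxy)-2-[3,4-bis(benzyloxy)phenyl]-5-hydroxy-6,8-dimethoxy-4H-chromen-4-one
Product: 13 5,7-bis(benzyloxy)-2-[3,4-bis(benzyloxy)phenyl]-6,8-dimethoxy-4H-chromen-4-one
Conditions: BnBr, K2CO3, KI (cat.), DMF, 70 °C
Reagents that add atoms: benzyl bromide, BrCc1ccccc1
Why: Williamson ether synthesis on the chelated 5-OH; hydrogen bonding to the C4 carbonyl and the neighbouring 6-methoxy group slow it, hence DMF, iodide catalysis and heat, and capping O5 is what makes the enone double bond amenable to epoxidation.

Step 8
Reactants: 13 5,7-bis(benzyloxy)-2-[3,4-bis(benzyloxy)phenyl]-6,8-dimethoxy-4H-chromen-4-one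
Product: 15 5,7-bis(benzyloxy)-2-[3,4-bis(benzyloxy)phenyl]-3-hydroxy-6,8-dimethoxy-4H-chromen-4-one, via epoxide 14 (not isolated)
Conditions: DMDO (acetone solution), CH2Cl2, 0 °C to rt; evaporate; then p-TsOH·H2O (cat.), CH2Cl2, rt
Reagents that add atoms: dimethyldioxirane, CC1(C)OO1
Why: Dioxirane epoxidation of the C2–C3 double bond of a 5-O-protected flavone, then acid-catalysed opening of the epoxide at C2 (a cation stabilised by O1 and ring B) and loss of the C3 proton; this is the established two-stage flavone-to-flavonol oxidation, and both stereocentres of racemic 14 are erased.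

Step 9
Reactants: 15 5,7-bis(benzyloxy)-2-[3,4-bis(benzyloxy)phenyl]-3-hydroxy-6,8-dimethoxy-4H-chromen-4-one
Product: 16 2-(3,4-dihydroxyphenyl)-3,5,7-trihydroxy-6,8-dimethoxy-4H-chromen-4-one
Conditions: H2 (1 atm), 10% Pd/C, THF/MeOH, rt
Reagents that add atoms: none
Why: Hydrogenolysis of the four benzyl ethers over palladium on carbon under neutral conditions; aryl methyl ethers and the pyranone double bond are not touched, and the oxidation-sensitive polyphenol is released only here.

## Compound list

1 | 2,6-dimethoxyphenol | COc1cccc(OC)c1O | starting material
2 | 2-(benzyloxy)-1,3-dimethoxybenzene | COc1cccc(OC)c1OCc1ccccc1 | intermediate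
3 | 3-(benzyloxy)-1,5-dibromo-2,4-dimethoxybenzene | COc1c(Br)cc(Br)c(OC)c1OCc1ccccc1 | intermediate
4 | 2,2'-[5-(benzyloxy)-4,6-dimethoxy-1,3-phenylene]bis(4,4,5,5-tetramethyl-1,3,2-dioxaborolane) | COc1c(B2OC(C)(C)C(C)(C)O2)cc(B2OC(C)(C)C(C)(C)O2)c(OC)c1OCc1ccccc1 | intermediate
5 | 5-(benzyloxy)-4,6-dimethoxybenzene-1,3-diol | COc1c(O)cc(O)c(OC)c1OCc1ccccc1 | intermediate
6 | 5-(benzyloxy)-2-iodo-4,6-dimethoxybenzene-1,3-diol | COc1c(O)c(I)c(O)c(OC)c1OCc1ccccc1 | intermediate
7 | 3,4-bis(benzyloxy)benzaldehyde | O=Cc1ccc(OCc2ccccc2)c(OCc2ccccc2)c1 | starting material
8 | 1,2-bis(benzyloxy)-4-ethynylbenzene | C#Cc1ccc(OCc2ccccc2)c(OCc2ccccc2)c1 | intermediate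
9 | carbon monoxide | [C-]#[O+] | starting material
10 | 1-[4-(benzyloxy)-2,6-dihydroxy-3,5-dimethoxyphenyl]-3-[3,4-bis(benzyloxy)phenyl]prop-2-yn-1-one | COc1c(O)c(C(=O)C#Cc2ccc(OCc3ccccc3)c(OCc3ccccc3)c2)c(O)c(OC)c1OCc1ccccc1 | intermediate
11 | (2E)-1-[4-(benzyloxy)-2,6-dihydroxy-3,5-dimethoxyphenyl]-3-[3,4-bis(benzyloxy)phenyl]-3-(diethylamino)prop-2-en-1-one | CCN(CC)/C(=C/C(=O)c1c(O)c(OC)c(OCc2ccccc2)c(OC)c1O)c1ccc(OCc2ccccc2)c(OCc2ccccc2)c1 | intermediate
12 | 7-(benzyloxy)-2-[3,4-bis(benzyloxy)phenyl]-5-hydroxy-6,8-dimethoxy-4H-chromen-4-one | COc1c(OCc2ccccc2)c(OC)c2oc(-c3ccc(OCc4ccccc4)c(OCc4ccccc4)c3)cc(=O)c2c1O | intermediate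
13 | 5,7-bis(benzyloxy)-2-[3,4-bis(benzyloxy)phenyl]-6,8-dimethoxy-4H-chromen-4-one | COc1c(OCc2ccccc2)c(OC)c2oc(-c3ccc(OCc4ccccc4)c(OCc4ccccc4)c3)cc(=O)c2c1OCc1ccccc1 | intermediate
14 | 5,7-bis(benzyloxy)-2-[3,4-bis(benzyloxy)phenyl]-2,3-epoxy-6,8-dimethoxy-2,3-dihydro-4H-chromen-4-one (racemic, cis-fused epoxide, one enantiomer drawn) | COc1c(OCc2ccccc2)c(OC)c2O[C@@]3(c4ccc(OCc5ccccc5)c(OCc5ccccc5)c4)O[C@H]3C(=O)c2c1OCc1ccccc1 | intermediate
15 | 5,7-bis(benzyloxy)-2-[3,4-bis(benzyloxy)phenyl]-3-hydroxy-6,8-dimethoxy-4H-chromen-4-one | COc1c(OCc2ccccc2)c(OC)c2oc(-c3ccc(OCc4ccccc4)c(OCc4ccccc4)c3)c(O)c(=O)c2c1OCc1ccccc1 | intermediate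
16 | 2-(3,4-dihydroxyphenyl)-3,5,7-trihydroxy-6,8-dimethoxy-4H-chromen-4-one (3,5,7,3',4'-pentahydroxy-6,8-dimethoxyflavone) | COc1c(O)c(OC)c2oc(-c3ccc(O)c(O)c3)c(O)c(=O)c2c1O | target

## Step count and risk

Total step count: 9. Longest linear sequence: 8 steps (steps 1, 2, 3, 4, 6, 7, 8, 9 from 1); step 5 is the one-step side branch from 7.

**Step 6 (key step).**
- What may go wrong: interception of the aroyl palladium intermediate by diethylamine to give an amide; coupling without CO insertion followed by closure to a benzofuran; reductive loss of iodine; 5-exo closure to an aurone; oxidative decay of the free iodoresorcinol before it reacts. The aryl iodide is flanked on both sides and very electron-rich, so oxidative addition is the slow point and side paths gain time.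
- Fallback (polar bond formation in place of the palladium–CO event): from 6, both hydroxyls would be capped with chloromethyl methyl ether and iPr2NEt to give 5-(benzyloxy)-2-iodo-4,6-dimethoxy-1,3-bis(methoxymethoxy)benzene F1. Alkyne 8 would be deprotonated with n-BuLi and acylated with N-methoxy-N-methylcarbamoyl chloride to give the Weinreb amide 3-[3,4-bis(benzyloxy)phenyl]-N-methoxy-N-methylprop-2-ynamide F2. Iodine–lithium exchange on F1 (n-BuLi, THF, −78 °C) and addition of the aryllithium to F2 would give the protected ynone 1-[4-(benzyloxy)-3,5-dimethoxy-2,6-bis(methoxymethoxy)phenyl]-3-[3,4-bis(benzyloxy)phenyl]prop-2-yn-1-one F3. HCl in methanol would remove both acetal groups to give ynone 10, which on warming with diethylamine in ethanol rejoins the route at 12.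

**Step 3.**
- What may go wrong: incomplete borylation of the second C–Br bond, protodebromination or protodeboronation leaving a mono-phenol, and over-oxidation of the electron-rich resorcinol by alkaline peroxide.
- Fallback: from 3, direct palladium-catalysed hydroxylation of both C–Br bonds with KOH (Pd2(dba)3, tBuXPhos, dioxane/H2O, 100 °C) would form the two C–O bonds without boron and without peroxide, arriving at 5. It makes no new compound.

**Step 4.**
- What may go wrong: oxidation of the para-methoxyphenol units to a quinone with loss of a methyl group instead of ring substitution, and light- or air-induced loss of iodine from the product.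
- Fallback: from 5, protection with chloromethyl methyl ether and iPr2NEt would give 5-(benzyloxy)-4,6-dimethoxy-1,3-bis(methoxymethoxy)benzene F4. Directed ortho-lithiation at the only ring C–H, flanked by the two acetal ethers (n-BuLi, THF, −40 to 0 °C), and quenching with I2 would give the iodide F1 described under step 6. HCl in methanol would return to 6. Should both this and the step 6 fallback be needed, the aryllithium from F4 could be acylated directly with F2.

**Step 8.**
- What may go wrong: slow epoxidation of the electron-poor enone double bond, which leaves time for oxidation at the benzylic C–H bonds of the benzyl ethers or on the electron-rich rings; and opening of the epoxide by water or with ring contraction instead of isomerisation to the enol.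
- Fallback: from 13, deprotonation at C3 with LiN(iPr)2 (THF, −78 °C) and trapping with B(OMe)3 would give dimethyl {5,7-bis(benzyloxy)-2-[3,4-bis(benzyloxy)phenyl]-6,8-dimethoxy-4-oxo-4H-chromen-3-yl}boronate F5. Oxidation with H2O2 in acetic acid would give 15.

**Step 9.**
- What may go wrong: partial reduction of the C2–C3 double bond on prolonged exposure, and air oxidation of the liberated polyphenol during filtration and concentration.
- Fallback: from 15, Lewis-acid debenzylation with BCl3 and pentamethylbenzene as cation scavenger (CH2Cl2, −78 °C), quenched cold so that the 6-methoxy group next to the boron-chelated 5-oxygen is not cleaved, would give 16. It makes no new compound.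

## Further compounds

F1 | step 6 | 5-(benzyloxy)-2-iodo-4,6-dimethoxy-1,3-bis(methoxymethoxy)benzene | COCOc1c(I)c(OCOC)c(OC)c(OCc2ccccc2)c1OC
F2 | step 6 | 3-[3,4-bis(benzyloxy)phenyl]-N-methoxy-N-methylprop-2-ynamide | CON(C)C(=O)C#Cc1ccc(OCc2ccccc2)c(OCc2ccccc2)c1
F3 | step 6 | 1-[4-(benzyloxy)-3,5-dimethoxy-2,6-bis(methoxymethoxy)phenyl]-3-[3,4-bis(benzyloxy)phenyl]prop-2-yn-1-one | COCOc1c(C(=O)C#Cc2ccc(OCc3ccccc3)c(OCc3ccccc3)c2)c(OCOC)c(OC)c(OCc2ccccc2)c1OC
F0 | step 3 | none | none
F4 | step 4 | 5-(benzyloxy)-4,6-dimethoxy-1,3-bis(methoxymethoxy)benzene | COCOc1cc(OCOC)c(OC)c(OCc2ccccc2)c1OC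
F5 | step 8 | dimethyl {5,7-bis(benzyloxy)-2-[3,4-bis(benzyloxy)phenyl]-6,8-dimethoxy-4-oxo-4H-chromen-3-yl}boronate | COB(OC)c1c(-c2ccc(OCc3ccccc3)c(OCc3ccccc3)c2)oc2c(OC)c(OCc3ccccc3)c(OC)c(OCc3ccccc3)c2c1=O
F0 | step 9 | none | none
A1 | alternative 1 | 5,7-bis(benzyloxy)-2-[3,4-bis(benzyloxy)phenyl]-6,8-dimethoxy-4H-chromen-4-one (same structure as 13) | COc1c(OCc2ccccc2)c(OC)c2oc(-c3ccc(OCc4ccccc4)c(OCc4ccccc4)c3)cc(=O)c2c1OCc1ccccc1
A2 | alternative 1 | 3,5-bis(benzyloxy)-2,4-dimethoxy-6-[2-(triphenyl-λ5-phosphanylidene)acetyl]phenyl 3,4-bis(benzyloxy)benzoate | COc1c(OCc2ccccc2)c(OC)c(OC(=O)c2ccc(OCc3ccccc3)c(OCc3ccccc3)c2)c(C(=O)C=P(c2ccccc2)(c2ccccc2)c2ccccc2)c1OCc1ccccc1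
A3 | alternative 2 | 5,7-bis(benzyloxy)-2-[3,4-bis(benzyloxy)phenyl]-6,8-dimethoxychromane-3,4-diol (racemic, drawn as the 2,3-trans-3,4-cis isomer) | COc1c(OCc2ccccc2)c(OC)c2O[C@@H](c3ccc(OCc4ccccc4)c(OCc4ccccc4)c3)[C@H](O)[C@H](O)c2c1OCc1ccccc1
A4 | alternative 2 | 2,4-bis(benzyloxy)-6-{1-[3,4-bis(benzyloxy)phenyl]-2-oxoethoxy}-3,5-dimethoxybenzaldehyde (racemic) | COc1c(OCc2ccccc2)c(OC)c(OC(C=O)c2ccc(OCc3ccccc3)c(OCc3ccccc3)c2)c(C=O)c1OCc1ccccc1
A5 | alternative 3 | 3,5,7-tris(benzyloxy)-2-[3,4-bis(benzyloxy)phenyl]-6,8-dimethoxy-4H-chromen-4-one | COc1c(OCc2ccccc2)c(OC)c2oc(-c3ccc(OCc4ccccc4)c(OCc4ccccc4)c3)c(OCc3ccccc3)c(=O)c2c1OCc1ccccc1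
A6 | alternative 3 | 2-(benzyloxy)-1-[2,4-bis(benzyloxy)-6-bromo-3,5-dimethoxyphenyl]-3-[3,4-bis(benzyloxy)phenyl]propane-1,3-dione (racemic at the central carbon, enolisable) | COc1c(OCc2ccccc2)c(OC)c(Br)c(C(=O)C(OCc2ccccc2)C(=O)c2ccc(OCc3ccccc3)c(OCc3ccccc3)c2)c1OCc1ccccc1
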